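## Retrosynthetic overview

- Numbering (tricyclo[5.4.0.0(2,8)]undecane): cyclobutane C1–C2–C8–C7; enone ring C1, C7–C11 (C9 = ketone, C10=C11); seven-membered ring C2–C8 (C3 tiglate, C5 angelate, C6 = CMe2).
- The C5 angelate goes on last. Before that, the C3 tiglate and the C5 alcohol both come from a 3-hydroxy-5-ketone by one Evans–Tishchenko reduction with tiglaldehyde.
- Ring C2–C8 is closed last, at C6–C7, by a copper hydride reductive aldol of an isopropenyl ketone onto a C7 cyclobutanone. The C7 hydroxyl is then removed by radical deoxygenation and the C9 oxygen becomes the enone.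
- The cyclobutane and the six-membered ring are formed together one step earlier by intramolecular vinylketene–alkene (2+2) cycloaddition of an acyclic trienoic acid. That acid is built by an auxiliary acetate aldol (C3), a Weinreb ketone synthesis (C6) and a vinylogous Mukaiyama aldol (C9).
- Enabling feature: C6 is α to the C5 ketone and carries both methyl groups, so it is a non-stereogenic enolate carbon. C7 is a cyclobutanone carbonyl held cis-1,3 to the C2 side chain on ring C1–C2–C8–C7, on the face anti to the C9–C11 bridge.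

Key step: step 13

Assumption: the SiCl4–bisphosphoramide vinylogous aldol is taken to attack the Re face of aldehydes with the (R,R)-catalyst, so the (S,S)-catalyst is specified for the Si-face attack needed in step 9; if the sense is the opposite, the antipodal catalyst is used and no compound changes.

## Route

Step 1
Reactants: 1 2-[(tert-butyldimethylsilyl)oxy]acetaldehyde; 2 2-(triphenylphosphoranylidene)propanal
Product: 3 (2E)-4-[(tert-butyldimethylsilyl)oxy]-2-methylbut-2-enal
Conditions: toluene, 80 °C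
Reagents that add atoms: none
Why: Wittig olefination with a stabilised α-methyl formyl ylide should give the trisubstituted enal with E geometry, as is usual for stabilised ylides.

Step 2
Reactants: 3 enal; 4 (4S)-3-acetyl-4-benzyl-1,3-thiazolidine-2-thione
Product: 6 (3R,4E)-3-hydroxy aldol adduct on the thiazolidinethione, via chlorotitanium enolate 5 (not isolated)
Conditions: 4, TiCl4 (1.1 equiv), iPr2NEt (1.1 equiv), CH2Cl2, −78 to −40 °C; then 3, −78 °C
Reagents that add atoms: none
Why: Auxiliary-controlled titanium acetate aldol, in which the chelated enolate 5 is shielded on one face by the benzyl group and should add through a closed transition state to the Re face of the enal, setting the carbinol (later C3) as R; the diastereomers are separable.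

Step 3
Reactants: 6 aldol adduct
Product: 7 (3R,4E)-3,6-bis(silyl ether) of the N-acyl thiazolidinethione
Conditions: TBSOTf, 2,6-lutidine, CH2Cl2, −78 to 0 °C
Reagents that add atoms: tert-butyldimethylsilyl trifluoromethanesulfonate, CC(C)(C)[Si](C)(C)OS(=O)(=O)C(F)(F)F
Why: Silylation of the secondary allylic alcohol with a silyl triflate and a hindered base is routine and blocks retro-aldol cleavage.

Step 4
Reactants: 7 silylated N-acyl thiazolidinethione
Product: 8 (3R,4E)-3,6-bis[(tert-butyldimethylsilyl)oxy]-N-methoxy-N,4-dimethylhex-4-enamide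
Conditions: MeNHOMe·HCl, imidazole, CH2Cl2, 23 °C
Reagents that add atoms: N,O-dimethylhydroxylamine hydrochloride, Cl.CNOC
Why: The thiazolidinethione is an activated amide and should be displaced directly by the hydroxylamine (aminolysis) without touching the silyl ethers or the stereocentre.

Step 5
Reactants: 8 Weinreb amide; 9 prop-1-en-2-ylmagnesium bromide
Product: 10 (5R,6E)-5,8-bis[(tert-butyldimethylsilyl)oxy]-2,6-dimethylocta-1,6-dien-3-one
Conditions: THF, 0 °C; aq. NH4Cl
Reagents that add atoms: none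
Why: Weinreb ketone synthesis, in which N-methoxy chelation of magnesium prevents a second addition so that the isopropenyl ketone is released only on work-up.

Step 6
Reactants: 10 bis-silyl ether
Product: 11 (5R,6E)-5-[(tert-butyldimethylsilyl)oxy]-8-hydroxy-2,6-dimethylocta-1,6-dien-3-one
Conditions: HF·pyridine, pyridine, THF, 0 °C
Reagents that add atoms: none
Why: Buffered HF·pyridine should cleave the primary allylic silyl ether much faster than the hindered secondary one (steric differentiation of silyl ethers).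

Step 7
Reactants: 11 allylic alcohol
Product: 12 (2E,4R)-4-[(tert-butyldimethylsilyl)oxy]-3,7-dimethyl-6-oxoocta-2,7-dienal
Conditions: Dess–Martin periodinane, CH2Cl2, 0 to 23 °C
Reagents that add atoms: none
Why: Dess–Martin oxidation of the primary allylic alcohol should give the enal under near-neutral conditions without alkene isomerisation or β-elimination of the silyloxy ketone.

Step 8
Reactants: 13 methyl 3-methylbut-2-enoate
Product: 14 tert-butyl[(1-methoxy-3-methylbuta-1,3-dien-1-yl)oxy]dimethylsilane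
Conditions: LiN(iPr)2, THF, −78 °C; TBSCl, DMPU, −78 to 0 °C
Reagents that add atoms: tert-butyldimethylsilyl chloride, CC(C)(C)[Si](C)(C)Cl
Why: γ-Deprotonation of the unsaturated ester and O-silylation give the silyl dienol ether (silyl ketene acetal formation).

Step 9
Reactants: 12 enal; 14 silyl dienol ether
Product: 15 methyl (2E,5S,6E,8R)-8-[(tert-butyldimethylsilyl)oxy]-5-hydroxy-3,7,11-trimethyl-10-oxododeca-2,6,11-trienoate
Conditions: SiCl4 (1.1 equiv), (S,S)-binaphthyldiamine-derived bisphosphoramide (5 mol %), iPr2NEt (10 mol %), CH2Cl2, −78 °C; aq. KF/NaHCO3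
Reagents that add atoms: none
Why: Catalytic enantioselective vinylogous Mukaiyama aldol, in which the chiral Lewis-base-bound chlorosilyl cation activates only the aldehyde, the dienolate reacts at its γ-carbon, and catalyst control should set the new carbinol (later C9) as S by Si-face attack; the geometry of the 2,3-alkene is of no consequence because it is erased in step 12.

Step 10
Reactants: 15 hydroxy ester
Product: 16 methyl (2E,5S,6E,8R)-8-[(tert-butyldimethylsilyl)oxy]-3,7,11-trimethyl-10-oxo-5-[(triethylsilyl)oxy]dodeca-2,6,11-trienoate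
Conditions: Et3SiCl, imidazole, DMF, 0 °C
Reagents that add atoms: chlorotriethylsilane, CC[Si](CC)(CC)Cl
Why: Silylation with the chloride and imidazole protects the carbinol without forming a silyl enol ether from the ketone, and a triethylsilyl ether can later be removed beside the tert-butyldimethylsilyl ether.

Step 11
Reactants: 16 methyl ester
Product: 17 (2E,5S,6E,8R)-8-[(tert-butyldimethylsilyl)oxy]-3,7,11-trimethyl-10-oxo-5-[(triethylsilyl)oxy]dodeca-2,6,11-trienoic acid
Conditions: Me3SnOH, 1,2-dichloroethane, 70 °C; cold 0.1 M HCl wash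
Reagents that add atoms: trimethyltin hydroxide, C[Sn](C)(C)O
Why: Trimethyltin hydroxide cleaves the methyl ester under nearly neutral conditions (mild ester hydrolysis), which should avoid β-elimination of the silyloxy ketone and conjugate addition to the isopropenyl ketone.

Step 12
Reactants: 17 trienoic acid
Product: 20 (1R,4S,5R,7R)-7-[(1R)-1-[(tert-butyldimethylsilyl)oxy]-4-methyl-3-oxopent-4-en-1-yl]-7-methyl-2-methylidene-4-[(triethylsilyl)oxy]bicyclo[3.1.1]heptan-6-one, via acid chloride 18 (not isolated), via vinylketene 19 (not isolated)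
Conditions: 1-chloro-N,N,2-trimethylprop-1-en-1-amine, CH2Cl2, 0 to 23 °C; then slow addition to Et3N, toluene, 110 °C (high dilution)
Reagents that add atoms: none
Why: Intramolecular vinylketene–alkene (2+2) cycloaddition, in which dehydrochlorination at the C3 methyl gives 19, whose carbonyl carbon bonds to C6 and whose α-carbon bonds to the more substituted C7 of the trisubstituted alkene, closing the cyclobutanone and the six-membered ring at once; the E alkene places the methyl group syn and the side chain anti to the three-carbon bridge (suprafacial addition), the silyloxy group on the tether should set the face by avoiding 1,3-allylic strain with the cis methyl group while the exocyclic allylic silyloxy centre should have only a minor influence, and the minor diastereomer is removed by chromatography.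

Step 13
Reactants: 20 bicyclic cyclobutanone with isopropenyl ketone side chain
Product: 22 tricyclic aldol (7-hydroxy-5-ketone; 3-OTBS, 9-OSiEt3, 11-methylidene), via copper enolate 21 (not isolated)
Conditions: [(Ph3P)CuH]6 (0.35 equiv), toluene, −40 to 0 °C; aq. NH4Cl
Reagents that add atoms: none
Why: Conjugate addition of copper hydride to the isopropenyl ketone, the only enone present, gives monovalent copper enolate 21 regiospecifically at the future C6, which now carries both methyl groups. This enolate adds to the strained C7 cyclobutanone carbonyl and closes the seven-membered ring C2–C8 by a 7-(enolexo)-exo-trig aldol, forming the C6–C7 bond between two fully substituted carbons; relief of the strain of the sp2 carbon in the four-membered ring should drive the addition. The closest known reaction type is the copper hydride mediated reductive aldol cyclisation of keto enones. The only new stereocentre, C7, is fixed by the tether: the side chain sits on C2 anti to the C9–C11 bridge and cis-1,3 to C7 on the cyclobutane, so C6 can reach the carbonyl only from that face and the hydroxyl must point to the bridge side; C6 is not stereogenic. The step needs chemoselective hydride delivery to the terminal enone beside the cyclobutanone and the 1,1-disubstituted alkene, which this reagent provides, and it needs the C9 oxygen to be a silyl ether and not yet a ketone, so that the new tertiary cyclobutanol is not β to a ring carbonyl and cannot open the four-membered ring by retro-aldol cleavage.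

Step 14
Reactants: 22 tricyclic aldol
Product: 23 7-O-(methoxyoxalyl) ester of 22
Conditions: ClC(O)CO2Me, pyridine, DMAP (cat.), CH2Cl2, 0 to 23 °C
Reagents that add atoms: methyl chlorooxoacetate, COC(=O)C(=O)Cl
Why: Acylation of the hindered tertiary alcohol with the small, highly electrophilic oxalyl chloride half-ester gives the mixed oxalate needed for radical C–O cleavage, and no alkoxide is generated, so the aldol cannot revert.

Step 15
Reactants: 23 tertiary methyl oxalate
Product: 25 deoxygenated tricycle (7-H; 5-ketone, 3-OTBS, 9-OSiEt3, 11-methylidene), via cyclobutyl radical 24 (not isolated)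
Conditions: Bu3SnH, AIBN (cat.), toluene, 110 °C
Reagents that add atoms: none
Why: Radical deoxygenation of a tertiary alkyl methyl oxalate (Barton–McCombie type), in which C–O scission gives radical 24 and hydrogen transfer from the stannane can place hydrogen only on the bridge side because C6 holds the other position in the ring, so C7 is set as in the target; elimination is impossible because both neighbours are bridgeheads or quaternary.

Step 16
Reactants: 25 bis-silyl ether
Product: 26 9-hydroxy tricycle (5-ketone, 3-OTBS, 11-methylidene)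
Conditions: PPTS (0.2 equiv), MeOH/CH2Cl2, 0 °C
Reagents that add atoms: none
Why: Acidic methanolysis should remove the secondary triethylsilyl ether selectively beside the more hindered tert-butyldimethylsilyl ether.

Step 17
Reactants: 26 secondary alcohol
Product: 28 3-[(tert-butyldimethylsilyl)oxy]-2,6,6,11-tetramethyltricyclo[5.4.0.0(2,8)]undec-10-ene-5,9-dione, via β,γ-unsaturated ketone 27 (not isolated)
Conditions: Dess–Martin periodinane, CH2Cl2, 23 °C; then DBU (0.1 equiv), 23 °C
Reagents that add atoms: none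
Why: Dess–Martin oxidation gives 27, and catalytic base moves the exocyclic alkene into conjugation (isomerisation through the dienolate) to give the 11-methyl enone; the bridgehead C8 cannot enolise, so nothing can epimerise.

Step 18
Reactants: 28 silyl ether
Product: 29 (1R,2R,3R,7S,8R)-3-hydroxy-2,6,6,11-tetramethyltricyclo[5.4.0.0(2,8)]undec-10-ene-5,9-dione
Conditions: HF·pyridine, THF, 0 to 23 °C
Reagents that add atoms: none
Why: Fluoride-mediated desilylation under buffered acidic conditions frees the C3 hydroxyl without retro-aldol cleavage of the β-hydroxy ketone.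

Step 19
Reactants: 29 β-hydroxy ketone; 30 (2E)-2-methylbut-2-enal (tiglaldehyde)
Product: 32 (1R,2R,3R,5R,7S,8R)-5-hydroxy-2,6,6,11-tetramethyl-9-oxotricyclo[5.4.0.0(2,8)]undec-10-en-3-yl (2E)-2-methylbut-2-enoate, via hemiacetal 31 (not isolated)
Conditions: 30 (6 equiv), SmI2 (0.3 equiv), THF, −10 °C
Reagents that add atoms: none
Why: Evans–Tishchenko reduction, in which the trivalent samarium alkoxide of hemiacetal 31 delivers hydride intramolecularly to the C5 ketone through a six-membered chelate, which should reduce C5 anti to the C3 oxygen (5R) and leave the tigloyl group on O3, so the two hydroxyls are differentiated and the tiglate is installed in one operation; the C9 enone has no β-hydroxyl and is not reduced.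

Step 20
Reactants: 32 hydroxy tiglate; 33 (2Z)-2-methylbut-2-enoic acid (angelic acid)
Product: 35 target, (1R,2R,3R,5R,7S,8R)-2,6,6,11-tetramethyl-9-oxotricyclo[5.4.0.0(2,8)]undec-10-ene-3,5-diyl 5-[(2Z)-2-methylbut-2-enoate] 3-[(2E)-2-methylbut-2-enoate], via mixed anhydride 34 (not isolated)
Conditions: 33, 2,4,6-trichlorobenzoyl chloride, Et3N, toluene, 23 °C; then 32, toluene, 80 °C
Reagents that add atoms: none
Why: Yamaguchi-type esterification, in which the alcohol attacks the unhindered angeloyl carbonyl of 34 and, without a nucleophilic amine catalyst, the Z geometry of the angeloyl group should be retained.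

## Compound list

1 | 2-[(tert-butyldimethylsilyl)oxy]acetaldehyde | O=CCO[Si](C)(C)C(C)(C)C | starting material
2 | 2-(triphenylphosphoranylidene)propanal | CC(C=O)=P(c1ccccc1)(c1ccccc1)c1ccccc1 | starting material
3 | (2E)-4-[(tert-butyldimethylsilyl)oxy]-2-methylbut-2-enal | O=C/C(C)=C/CO[Si](C)(C)C(C)(C)C | intermediate
4 | (4S)-3-acetyl-4-benzyl-1,3-thiazolidine-2-thione | CC(=O)N1[C@@H](Cc2ccccc2)CSC1=S | starting material
5 | trichlorotitanium enolate of 4 | C=C(O[Ti](Cl)(Cl)Cl)N1[C@@H](Cc2ccccc2)CSC1=S | intermediate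
6 | (3R,4E)-1-[(4S)-4-benzyl-2-thioxo-1,3-thiazolidin-3-yl]-6-[(tert-butyldimethylsilyl)oxy]-3-hydroxy-4-methylhex-4-en-1-one | O=C(C[C@@H](O)/C(C)=C/CO[Si](C)(C)C(C)(C)C)N1[C@@H](Cc2ccccc2)CSC1=S | intermediate
7 | (3R,4E)-1-[(4S)-4-benzyl-2-thioxo-1,3-thiazolidin-3-yl]-3,6-bis[(tert-butyldimethylsilyl)oxy]-4-methylhex-4-en-1-one | O=C(C[C@@H](O[Si](C)(C)C(C)(C)C)/C(C)=C/CO[Si](C)(C)C(C)(C)C)N1[C@@H](Cc2ccccc2)CSC1=S | intermediate
8 | (3R,4E)-3,6-bis[(tert-butyldimethylsilyl)oxy]-N-methoxy-N,4-dimethylhex-4-enamide | CON(C)C(=O)C[C@@H](O[Si](C)(C)C(C)(C)C)/C(C)=C/CO[Si](C)(C)C(C)(C)C | intermediate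
9 | prop-1-en-2-ylmagnesium bromide | CC(=C)[Mg]Br | starting material
10 | (5R,6E)-5,8-bis[(tert-butyldimethylsilyl)oxy]-2,6-dimethylocta-1,6-dien-3-one | C=C(C)C(=O)C[C@@H](O[Si](C)(C)C(C)(C)C)/C(C)=C/CO[Si](C)(C)C(C)(C)C | intermediate
11 | (5R,6E)-5-[(tert-butyldimethylsilyl)oxy]-8-hydroxy-2,6-dimethylocta-1,6-dien-3-one | C=C(C)C(=O)C[C@@H](O[Si](C)(C)C(C)(C)C)/C(C)=C/CO | intermediate
12 | (2E,4R)-4-[(tert-butyldimethylsilyl)oxy]-3,7-dimethyl-6-oxoocta-2,7-dienal | C=C(C)C(=O)C[C@@H](O[Si](C)(C)C(C)(C)C)/C(C)=C/C=O | intermediate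
13 | methyl 3-methylbut-2-enoate | CC(C)=CC(=O)OC | starting material
14 | tert-butyl[(1-methoxy-3-methylbuta-1,3-dien-1-yl)oxy]dimethylsilane | C=C(C)C=C(OC)O[Si](C)(C)C(C)(C)C | intermediate
15 | methyl (2E,5S,6E,8R)-8-[(tert-butyldimethylsilyl)oxy]-5-hydroxy-3,7,11-trimethyl-10-oxododeca-2,6,11-trienoate | C=C(C)C(=O)C[C@@H](O[Si](C)(C)C(C)(C)C)/C(C)=C/[C@@H](O)C/C(C)=C/C(=O)OC | intermediate
16 | methyl (2E,5S,6E,8R)-8-[(tert-butyldimethylsilyl)oxy]-3,7,11-trimethyl-10-oxo-5-[(triethylsilyl)oxy]dodeca-2,6,11-trienoate | C=C(C)C(=O)C[C@@H](O[Si](C)(C)C(C)(C)C)/C(C)=C/[C@@H](O[Si](CC)(CC)CC)C/C(C)=C/C(=O)OC | intermediate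
17 | (2E,5S,6E,8R)-8-[(tert-butyldimethylsilyl)oxy]-3,7,11-trimethyl-10-oxo-5-[(triethylsilyl)oxy]dodeca-2,6,11-trienoic acid | C=C(C)C(=O)C[C@@H](O[Si](C)(C)C(C)(C)C)/C(C)=C/[C@@H](O[Si](CC)(CC)CC)C/C(C)=C/C(=O)O | intermediate
18 | acid chloride of 17 | C=C(C)C(=O)C[C@@H](O[Si](C)(C)C(C)(C)C)/C(C)=C/[C@@H](O[Si](CC)(CC)CC)C/C(C)=C/C(Cl)=O | intermediate
19 | vinylketene, (5S,6E,8R)-8-[(tert-butyldimethylsilyl)oxy]-7,11-dimethyl-3-methylidene-5-[(triethylsilyl)oxy]dodeca-1,6,11-triene-1,10-dione | C=C(C)C(=O)C[C@@H](O[Si](C)(C)C(C)(C)C)/C(C)=C/[C@@H](O[Si](CC)(CC)CC)CC(=C)C=C=O | intermediate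
20 | (1R,4S,5R,7R)-7-[(1R)-1-[(tert-butyldimethylsilyl)oxy]-4-methyl-3-oxopent-4-en-1-yl]-7-methyl-2-methylidene-4-[(triethylsilyl)oxy]bicyclo[3.1.1]heptan-6-one (7-methyl syn to C2–C4, 4-silyloxy cis to C6) | C=C(C)C(=O)C[C@@H](O[Si](C)(C)C(C)(C)C)[C@@]1(C)[C@@H]2[C@@H](O[Si](CC)(CC)CC)CC(=C)[C@H]1C2=O | intermediate
21 | monovalent copper enolate from hydride addition to the terminal CH2 of 20 | CC(C)=C(O[Cu])C[C@@H](O[Si](C)(C)C(C)(C)C)[C@@]1(C)[C@@H]2[C@@H](O[Si](CC)(CC)CC)CC(=C)[C@H]1C2=O | intermediate
22 | 3-[(tert-butyldimethylsilyl)oxy]-7-hydroxy-2,6,6-trimethyl-11-methylidene-9-[(triethylsilyl)oxy]tricyclo[5.4.0.0(2,8)]undecan-5-one (C1, C2, C3, C8 as in 35; 7-OH on the side of the C9–C11 bridge; 9-silyloxy cis to C7) | O=C1C[C@@H](O[Si](C)(C)C(C)(C)C)[C@@]2(C)[C@@H]3[C@@H](O[Si](CC)(CC)CC)CC(=C)[C@H]2[C@]3(O)C1(C)C | intermediate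
23 | methyl oxalate ester of the 7-hydroxyl of 22 | O=C1C[C@@H](O[Si](C)(C)C(C)(C)C)[C@@]2(C)[C@@H]3[C@@H](O[Si](CC)(CC)CC)CC(=C)[C@H]2[C@]3(OC(=O)C(=O)OC)C1(C)C | intermediate
24 | C7-centred tertiary cyclobutyl radical from 23 | O=C1C[C@@H](O[Si](C)(C)C(C)(C)C)[C@@]2(C)[C@@H]3[C@@H](O[Si](CC)(CC)CC)CC(=C)[C@H]2[C]3C1(C)C | intermediate
25 | 3-[(tert-butyldimethylsilyl)oxy]-2,6,6-trimethyl-11-methylidene-9-[(triethylsilyl)oxy]tricyclo[5.4.0.0(2,8)]undecan-5-one (C1, C2, C3, C7, C8 as in 35; 9-silyloxy cis to C7) | O=C1C[C@@H](O[Si](C)(C)C(C)(C)C)[C@@]2(C)[C@@H]3[C@@H](O[Si](CC)(CC)CC)CC(=C)[C@H]2[C@@H]3C1(C)C | intermediate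
26 | 3-[(tert-butyldimethylsilyl)oxy]-9-hydroxy-2,6,6-trimethyl-11-methylidenetricyclo[5.4.0.0(2,8)]undecan-5-one (ring centres as in 35; 9-OH cis to C7) | O=C1C[C@@H](O[Si](C)(C)C(C)(C)C)[C@@]2(C)[C@@H]3[C@@H](O)CC(=C)[C@H]2[C@@H]3C1(C)C | intermediate
27 | 3-[(tert-butyldimethylsilyl)oxy]-2,6,6-trimethyl-11-methylidenetricyclo[5.4.0.0(2,8)]undecane-5,9-dione (ring centres as in 35) | O=C1C[C@@H](O[Si](C)(C)C(C)(C)C)[C@@]2(C)[C@@H]3C(=O)CC(=C)[C@H]2[C@@H]3C1(C)C | intermediate
28 | 3-[(tert-butyldimethylsilyl)oxy]-2,6,6,11-tetramethyltricyclo[5.4.0.0(2,8)]undec-10-ene-5,9-dione (ring centres as in 35) | O=C1C[C@@H](O[Si](C)(C)C(C)(C)C)[C@@]2(C)[C@@H]3C(=O)C=C(C)[C@H]2[C@@H]3C1(C)C | intermediate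
29 | (1R,2R,3R,7S,8R)-3-hydroxy-2,6,6,11-tetramethyltricyclo[5.4.0.0(2,8)]undec-10-ene-5,9-dione | O=C1C[C@@H](O)[C@@]2(C)[C@@H]3C(=O)C=C(C)[C@H]2[C@@H]3C1(C)C | intermediate
30 | (2E)-2-methylbut-2-enal (tiglaldehyde) | O=C/C(C)=C/C | starting material
31 | hemiacetal of the C3 hydroxyl of 29 with 30 (bound to trivalent samarium in the flask) | O=C1C[C@@H](OC(O)/C(C)=C/C)[C@@]2(C)[C@@H]3C(=O)C=C(C)[C@H]2[C@@H]3C1(C)C | intermediate
32 | (1R,2R,3R,5R,7S,8R)-5-hydroxy-2,6,6,11-tetramethyl-9-oxotricyclo[5.4.0.0(2,8)]undec-10-en-3-yl (2E)-2-methylbut-2-enoate | O[C@@H]1C[C@@H](OC(=O)/C(C)=C/C)[C@@]2(C)[C@@H]3C(=O)C=C(C)[C@H]2[C@@H]3C1(C)C | intermediate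
33 | (2Z)-2-methylbut-2-enoic acid (angelic acid) | C/C=C(/C)C(=O)O | starting material
34 | (2Z)-2-methylbut-2-enoic 2,4,6-trichlorobenzoic anhydride | C/C=C(/C)C(=O)OC(=O)c1c(Cl)cc(Cl)cc1Cl | intermediate
35 | (1R,2R,3R,5R,7S,8R)-2,6,6,11-tetramethyl-9-oxotricyclo[5.4.0.0(2,8)]undec-10-ene-3,5-diyl 5-[(2Z)-2-methylbut-2-enoate] 3-[(2E)-2-methylbut-2-enoate] | C/C=C(/C)C(=O)O[C@@H]1C[C@@H](OC(=O)/C(C)=C/C)[C@@]2(C)[C@@H]3C(=O)C=C(C)[C@H]2[C@@H]3C1(C)C | target

## Step count and risks

Total steps: 20. Longest linear sequence: 19 (steps 1–7 and 9–20; step 8 is a one-step side branch).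

Step 13 (key step). What may go wrong: conjugate reduction without ring closure, so that the enolate is simply protonated on work-up, or reversal of the aldol at the metal alkoxide stage. Fallback: starting from 20, 1,4-hydrosilylation of the isopropenyl ketone (Et3SiH, RhCl(PPh3)3 cat., benzene, 50 °C) would give the tetrasubstituted triethylsilyl enol ether F1. Treatment with TiCl4 in CH2Cl2 at −78 °C would then activate the cyclobutanone for an intramolecular Mukaiyama aldol addition, and hydrolytic work-up returns to the route at 22.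

Step 14 (with step 15). What may go wrong: the tertiary C7 hydroxyl, flanked by two bridgeheads, the gem-dimethyl carbon and the nearby C9 silyl ether, may resist acylation. Fallback: starting from 22, the triethylsilyl ether is removed first (PPTS, MeOH, 0 °C) to give the syn-1,3-diol F2. Thiocarbonyldiimidazole (DMAP, toluene, 80 °C) closes the cyclic thionocarbonate F3 across O7 and O9, an intramolecular acylation of the hindered hydroxyl. Bu3SnH/AIBN (toluene, 110 °C) should then cleave the C–O bond at the more substituted C7, and hydrolytic work-up (K2CO3, MeOH) frees the C9 hydroxyl and comes back to the route at 26.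

Step 19. What may go wrong: the conjugated aldehyde may be too poor a hemiacetal partner and hydride donor, so that the ketone is not reduced. Fallback: starting from 29, the same samarium-catalysed Evans–Tishchenko reduction is run with 4-nitrobenzaldehyde to give the 3-(4-nitrobenzoate) 5-alcohol F4. Angeloylation as in step 20 gives F5, mild methanolysis (K2CO3, MeOH, 0 °C) removes the activated aryl ester to give the 3-hydroxy 5-angelate F6, and esterification with (2E)-2-methylbut-2-enoic acid (2,4,6-trichlorobenzoyl chloride, Et3N, then DMAP, toluene) comes back to the route at 35.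

Further compounds
F1 | step 13 | triethylsilyl enol ether of 20 (Me2C=C(OSiEt3)– side chain) | CC(C)=C(O[Si](CC)(CC)CC)C[C@@H](O[Si](C)(C)C(C)(C)C)[C@@]1(C)[C@@H]2[C@@H](O[Si](CC)(CC)CC)CC(=C)[C@H]1C2=O
F2 | step 14 | 3-[(tert-butyldimethylsilyl)oxy]-7,9-dihydroxy-2,6,6-trimethyl-11-methylidenetricyclo[5.4.0.0(2,8)]undecan-5-one | O=C1C[C@@H](O[Si](C)(C)C(C)(C)C)[C@@]2(C)[C@@H]3[C@@H](O)CC(=C)[C@H]2[C@]3(O)C1(C)C
F3 | step 14 | cyclic 7,9-thionocarbonate of F2 | O=C1C[C@@H](O[Si](C)(C)C(C)(C)C)[C@@]2(C)[C@@H]3[C@@H]4CC(=C)[C@H]2[C@]3(OC(=S)O4)C1(C)C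
F4 | step 19 | 5-hydroxy-2,6,6,11-tetramethyl-9-oxotricyclo[5.4.0.0(2,8)]undec-10-en-3-yl 4-nitrobenzoate | O[C@@H]1C[C@@H](OC(=O)c4ccc(cc4)[N+](=O)[O-])[C@@]2(C)[C@@H]3C(=O)C=C(C)[C@H]2[C@@H]3C1(C)C
F5 | step 19 | 5-angelate 3-(4-nitrobenzoate) diester | C/C=C(/C)C(=O)O[C@@H]1C[C@@H](OC(=O)c4ccc(cc4)[N+](=O)[O-])[C@@]2(C)[C@@H]3C(=O)C=C(C)[C@H]2[C@@H]3C1(C)C
F6 | step 19 | 3-hydroxy-2,6,6,11-tetramethyl-9-oxotricyclo[5.4.0.0(2,8)]undec-10-en-5-yl (2Z)-2-methylbut-2-enoate | C/C=C(/C)C(=O)O[C@@H]1C[C@@H](O)[C@@]2(C)[C@@H]3C(=O)C=C(C)[C@H]2[C@@H]3C1(C)C
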